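**Retrosynthetic overview**
- Target 18 comes from hydrolysis of one of the two equivalent methoxy groups of the symmetric bis(2-hydroxy-5-methoxy-6-methylquinone) 17, which comes from de-isopropylation and oxidation of the bis-hydroquinone 15.
- 15 is cut at C1–C6 and C4–C5 of each ring into the bis(cyclobutenedione) 6 and two molecules of the alkenyllithium 11; both six-membered rings form together in that one step, the only ring-forming step.
- Feature used: in ring A (carbonyls C1 and C4, OH at C2, tether at C3, OMe at C5, methyl at C6) the carbons C1–C4 carry the O, O, C, O pattern of a 3-alkoxy-4-alkylcyclobutenedione and C5–C6 are a 1-methoxyprop-1-en-2-yl unit. Ring B is the same ring with OH at C5, and the rings are joined C3 to C3 by (CH2)14.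
- 6 comes from the di-Grignard reagent of 1,14-dibromotetradecane and two molecules of diisopropyl squarate; 11 comes from (Z)-2-bromo-1-methoxyprop-1-ene, made from 1,1-dimethoxypropane.

Key step: step 5

Remark: the dehydrobromination in step 4 is expected to give both geometric isomers of the bromo enol ether; only the Z isomer (bromine cis to methoxy) is carried on.

**Step 1**
Reactants: 1 tetradecane-1,14-diol
Product: 2 1,14-dibromotetradecane
Conditions: 48% aq. HBr, conc. H2SO4, reflux
Reagents that add atoms: hydrogen bromide, Br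
Why: Acid-promoted SN2 substitution of both protonated primary hydroxyls by bromide is a standard conversion of an α,ω-diol into the dibromide, and no other functional group is present.

**Step 2**
Reactants: 2 1,14-dibromotetradecane; 3 diisopropyl squarate (2 equiv)
Product: 6 4,4'-(tetradecane-1,14-diyl)bis[3-(propan-2-yloxy)cyclobut-3-ene-1,2-dione], via di-Grignard reagent 4 (not isolated), via bis(hydroxycyclobutenone) 5 (not isolated)
Conditions: Mg, THF, 50 °C; 3 (2.5 equiv), THF, −78 °C, inverse addition; 1 M HCl; conc. HCl (cat.), CH2Cl2, rt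
Reagents that add atoms: diisopropyl squarate (second molecule of 3), CC(C)OC1=C(OC(C)C)C(=O)C1=O
Why: Magnesium insertion into both primary C–Br bonds gives 4, each end of which adds once (Grignard 1,2-addition) to a carbonyl of a separate molecule of the squarate ester, so that two molecules of 3 are consumed per chain while the excess and the inverse addition keep one squarate from being attacked twice, and acid then ionises each tertiary carbinol of 5 and hydrolyses the distal enol-ether carbon with loss of propan-2-ol, the established 1,3-carbonyl transposition that turns squarate adducts into 3-alkoxy-4-alkylcyclobutenediones.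

**Step 3**
Reactants: 7 1,1-dimethoxypropane
Product: 8 1-methoxyprop-1-ene (mixture of E and Z)
Conditions: TsOH·H2O (cat.), quinoline (cat.), neat, 100 °C, slow distillation through a fractionating column; distillate washed with cold aq. K2CO3, dried, redistilled
Reagents that add atoms: none
Why: Acid-catalysed loss of methanol from the acetal through the oxocarbenium ion (acetal cracking to an enol ether) is driven forward because the low-boiling enol ether and methanol distil from the higher-boiling acetal as they form.

**Step 4**
Reactants: 8 1-methoxyprop-1-ene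
Product: 10 (Z)-2-bromo-1-methoxyprop-1-ene, via 1,2-dibromo-1-methoxypropane 9 (not isolated)
Conditions: Br2 (1.0 equiv), pentane, −78 °C; then PhNEt2, −78 to 90 °C; spinning-band distillation
Reagents that add atoms: bromine, BrBr
Why: Electrophilic addition of bromine gives the α,β-dibromo ether 9, whose labile α-bromide ionises to an oxocarbenium ion that the amine deprotonates at C2 (bromination–dehydrobromination of an enol ether), which should favour bromine cis to methoxy as in the parent 2-bromovinyl ethers, the Z isomer being collected by fractional distillation.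

**Step 5**
Reactants: 6 4,4'-(tetradecane-1,14-diyl)bis[3-(propan-2-yloxy)cyclobut-3-ene-1,2-dione]; 10 (Z)-2-bromo-1-methoxyprop-1-ene (2 equiv)
Product: 15 2,2'-(tetradecane-1,14-diyl)bis[6-methoxy-5-methyl-3-(propan-2-yloxy)benzene-1,4-diol], via alkenyllithium 11 (not isolated), via bis-adduct 12 (not isolated), via bis(dienylketene) 13 (not isolated), via bis(cyclohexadienone) 14 (not isolated)
Conditions: 10 (2.6 equiv), t-BuLi (5.2 equiv), THF, −78 °C; cannulated into 6, THF, −78 °C; cold H2O, pH 7 buffer (NaH2PO4/Na2HPO4) work-up; then PhMe, 110 °C, Ar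
Reagents that add atoms: (Z)-2-bromo-1-methoxyprop-1-ene (second molecule of 10), Br/C(C)=C\OC
Why: Bromine–lithium exchange proceeds with retention to 11, in which lithium is chelated by the cis methoxy oxygen and is not anti to it, so LiOMe is not expelled at −78 °C; two molecules of 11 then add 1,2, one to the ketone-like carbonyl next to the isopropoxy-bearing carbon of each dione of 6, forming C1–C6 in ring A and C1'–C6' in ring B. On heating, each 4-alkenyl-4-hydroxycyclobutenone of 12 undergoes conrotatory 4π electrocyclic ring opening to the dienylketene 13, which closes by disrotatory 6π electrocyclisation of the ketene carbon onto the methoxy-bearing alkene terminus (C4–C5 and C4'–C5') to the dienone 14 and enolises to the hydroquinone. The closest known reaction is the Moore rearrangement of squarate-derived 4-alkenyl-4-hydroxycyclobutenones to hydroquinones, here run at both ends of one tether. Ring A and ring B are closed in the same way, by the thermal 6π electrocyclisation of a dienylketene that follows an intermolecular carbonyl addition. No stereocentre survives: the carbinol carbons of 12 and the sp3 methoxy-bearing carbons of 14 form without control and become sp2 on ring opening and aromatisation, and the alkene geometry of 11 is lost in the same way. The step needs site selectivity between the two carbonyls, secured because the other carbonyl is a deactivated vinylogous ester, and inward rotation of the alkenyl group, secured by the outward preference of the hydroxyl donor in the ring opening.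

**Step 6**
Reactants: 15 2,2'-(tetradecane-1,14-diyl)bis[6-methoxy-5-methyl-3-(propan-2-yloxy)benzene-1,4-diol]
Product: 17 3,3'-(tetradecane-1,14-diyl)bis(2-hydroxy-5-methoxy-6-methylcyclohexa-2,5-diene-1,4-dione), via bis(benzenetriol) 16 (not isolated)
Conditions: BCl3 (excess), CH2Cl2, −78 to 0 °C; H2O; then FeCl3, EtOAc/H2O, rt
Reagents that add atoms: none
Why: BCl3 cleaves the secondary isopropyl aryl ethers much faster than the methyl ethers (Lewis-acid ether cleavage with SN1-like ionisation of the secondary alkyl–oxygen bond), and FeCl3 oxidises the electron-rich 1,2,4-triol rings of 16 to the para-quinones, the stable tautomer of the hydroxyquinone, leaving a 2-hydroxy-5-methoxy pattern in each ring.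

**Step 7**
Reactants: 17 3,3'-(tetradecane-1,14-diyl)bis(2-hydroxy-5-methoxy-6-methylcyclohexa-2,5-diene-1,4-dione)
Product: 18 2,5-dihydroxy-3-[14-(2-hydroxy-5-methoxy-4-methyl-3,6-dioxocyclohexa-1,4-dien-1-yl)tetradecyl]-6-methylcyclohexa-2,5-diene-1,4-dione (CNP0130251.0)
Conditions: 0.1 M NaOH (2.7 equiv), THF/H2O, rt, N2, stopped at partial conversion; 1 M HCl; recovered 17 recycled
Reagents that add atoms: sodium hydroxide, [Na+].[OH-]
Why: Hydroxide adds to C5 of one methoxyquinone ring and expels methoxide (addition–elimination hydrolysis of a vinylogous ester); the two rings are equivalent, so the outcome is statistical, and a limiting charge of free hydroxide with recycling of recovered 17 should keep over-hydrolysis down, while the dihydroxyquinone ring of 18, once formed, is a dianion that reacts no further.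

**Compound list**
1 | tetradecane-1,14-diol | OCCCCCCCCCCCCCCO | starting material
2 | 1,14-dibromotetradecane | BrCCCCCCCCCCCCCCBr | intermediate
3 | diisopropyl squarate, 3,4-di(propan-2-yloxy)cyclobut-3-ene-1,2-dione | CC(C)OC1=C(OC(C)C)C(=O)C1=O | starting material
4 | tetradecane-1,14-diylbis(magnesium bromide) | Br[Mg]CCCCCCCCCCCCCC[Mg]Br | intermediate
5 | 4,4'-(tetradecane-1,14-diyl)bis[4-hydroxy-2,3-di(propan-2-yloxy)cyclobut-2-en-1-one] | CC(C)OC1=C(OC(C)C)C(O)(CCCCCCCCCCCCCCC2(O)C(OC(C)C)=C(OC(C)C)C2=O)C1=O | intermediate
6 | 4,4'-(tetradecane-1,14-diyl)bis[3-(propan-2-yloxy)cyclobut-3-ene-1,2-dione] | CC(C)OC1=C(CCCCCCCCCCCCCCC2=C(OC(C)C)C(=O)C2=O)C(=O)C1=O | intermediate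
7 | 1,1-dimethoxypropane | CCC(OC)OC | starting material
8 | 1-methoxyprop-1-ene (mixture of E and Z) | CC=COC | intermediate
9 | 1,2-dibromo-1-methoxypropane (mixture of diastereomers) | CC(Br)C(Br)OC | intermediate
10 | (Z)-2-bromo-1-methoxyprop-1-ene | Br/C(C)=C\OC | intermediate
11 | (E)-(1-methoxyprop-1-en-2-yl)lithium, lithium cis to methoxy | [Li]/C(C)=C\OC | intermediate
12 | 2,2'-(tetradecane-1,14-diyl)bis{4-hydroxy-4-[(Z)-1-methoxyprop-1-en-2-yl]-3-(propan-2-yloxy)cyclobut-2-en-1-one} (carbinol centres unassigned) | CO\C=C(C)/C1(O)C(OC(C)C)=C(CCCCCCCCCCCCCCC2=C(OC(C)C)C(O)(/C(C)=C\OC)C2=O)C1=O | intermediate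
13 | 2,2'-(tetradecane-1,14-diyl)bis[(3Z,5Z)-4-hydroxy-6-methoxy-5-methyl-3-(propan-2-yloxy)hexa-1,3,5-trien-1-one] | CO/C=C(C)\C(O)=C(OC(C)C)/C(CCCCCCCCCCCCCCC(=C=O)/C(OC(C)C)=C(O)\C(C)=C/OC)=C=O | intermediate
14 | 2,2'-(tetradecane-1,14-diyl)bis[4-hydroxy-6-methoxy-5-methyl-3-(propan-2-yloxy)cyclohexa-2,4-dien-1-one] (C6 centres unassigned) | COC1C(C)=C(O)C(OC(C)C)=C(CCCCCCCCCCCCCCC2=C(OC(C)C)C(O)=C(C)C(OC)C2=O)C1=O | intermediate
15 | 2,2'-(tetradecane-1,14-diyl)bis[6-methoxy-5-methyl-3-(propan-2-yloxy)benzene-1,4-diol] | CC(C)Oc1c(O)c(C)c(OC)c(O)c1CCCCCCCCCCCCCCc1c(O)c(OC)c(C)c(O)c1OC(C)C | intermediate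
16 | 3,3'-(tetradecane-1,14-diyl)bis(5-methoxy-6-methylbenzene-1,2,4-triol) | COc1c(C)c(O)c(O)c(CCCCCCCCCCCCCCc2c(O)c(O)c(C)c(OC)c2O)c1O | intermediate
17 | 3,3'-(tetradecane-1,14-diyl)bis(2-hydroxy-5-methoxy-6-methylcyclohexa-2,5-diene-1,4-dione) | COC1=C(C)C(=O)C(O)=C(CCCCCCCCCCCCCCC2=C(O)C(=O)C(C)=C(OC)C2=O)C1=O | intermediate
18 | 2,5-dihydroxy-3-[14-(2-hydroxy-5-methoxy-4-methyl-3,6-dioxocyclohexa-1,4-dien-1-yl)tetradecyl]-6-methylcyclohexa-2,5-diene-1,4-dione | COC1=C(C)C(=O)C(O)=C(CCCCCCCCCCCCCCC2=C(O)C(=O)C(C)=C(O)C2=O)C1=O | target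

Total step count: 7. Longest linear sequence: 5 steps (1, 2, 5, 6, 7; the branch 3, 4 joins at step 5).

**Steps most likely to fail**

Step 5. The alkenyllithium may lose LiOMe before it adds, the twofold addition may stop at one end, or the enol-ether carbinols may ionise during work-up. The fallback reverses the order of assembly; it sets out from 8, 3 and 2 (through 4) and rejoins the route at 15. Enol ether 8 is deprotonated at the oxygen-bearing carbon (t-BuLi, THF, −78 to 0 °C) to (1-methoxyprop-1-en-1-yl)lithium F1, which has no leaving group anti to lithium. F1 adds to 3 at −78 °C and the alkoxide is silylated in the flask with TMSCl to the silylated squarate adduct F2. The di-Grignard reagent 4 then adds to the remaining carbonyl of two molecules of F2 (THF, −78 to 0 °C) to give the bis-carbinol F3. TFAA/pyridine followed by aq. NaHCO3 ionises the free tertiary alcohols and removes propan-2-ol, giving the bis(cyclobutenone) F4, in which tether and alkenyl group sit on adjacent ring carbons. Heating in toluene at 110 °C brings about the same 4π opening and 6π closure and gives the bis(silyl ether) F5; dilute HCl in THF removes the silyl groups and gives 15.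

Step 4. The dehydrobromination may show poor geometric selectivity, and two volatile isomers may not separate by distillation. The fallback purifies at a non-volatile stage; it sets out from 8 and rejoins the route at 11. The unseparated bromide mixture from 8 (Br2, then PhNEt2) is treated with t-BuLi (Et2O, −78 °C) and then Bu3SnCl. The lithium isomer with lithium trans to methoxy fragments, while the chelated cis isomer is captured as tributyl[(Z)-1-methoxyprop-1-en-2-yl]stannane F6, which is purified by Kugelrohr distillation or chromatography on Et3N-deactivated silica. Tin–lithium exchange of F6 with n-BuLi (THF, −78 °C) delivers 11 directly for step 5.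

Step 7. Hydroxide attacks a substrate that is present as a dianion only slowly, so base-induced degradation and over-hydrolysis can compete, and three strongly acidic quinones are hard to separate. The fallback differentiates the rings before deprotection; it sets out from 15 and rejoins the route at 18. 15 is oxidised (FeCl3, EtOAc/H2O) with all ethers in place to the neutral bis(isopropoxy-methoxy-quinone) F7. One equivalent of NaOH (THF/H2O, 0 °C) hydrolyses a methoxy group on the uncharged quinone; the ring that has reacted becomes an anion, inert to further attack and extractable into aqueous base away from unreacted F7, giving the mono(hydroxyquinone) F8. BCl3 (CH2Cl2, −78 °C) removes both isopropyl groups from F8 and gives 18.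

**Further compounds**
F1 | step 5 | (1-methoxyprop-1-en-1-yl)lithium | [Li]C(OC)=CC
F2 | step 5 | 4-(1-methoxyprop-1-en-1-yl)-2,3-di(propan-2-yloxy)-4-[(trimethylsilyl)oxy]cyclobut-2-en-1-one | CC=C(OC)C1(O[Si](C)(C)C)C(OC(C)C)=C(OC(C)C)C1=O
F3 | step 5 | 1,1'-(tetradecane-1,14-diyl)bis{4-(1-methoxyprop-1-en-1-yl)-2,3-di(propan-2-yloxy)-4-[(trimethylsilyl)oxy]cyclobut-2-en-1-ol} | CC=C(OC)C1(O[Si](C)(C)C)C(OC(C)C)=C(OC(C)C)C1(O)CCCCCCCCCCCCCCC2(O)C(OC(C)C)=C(OC(C)C)C2(O[Si](C)(C)C)C(OC)=CC
F4 | step 5 | 3,3'-(tetradecane-1,14-diyl)bis{4-(1-methoxyprop-1-en-1-yl)-2-(propan-2-yloxy)-4-[(trimethylsilyl)oxy]cyclobut-2-en-1-one} | CC=C(OC)C1(O[Si](C)(C)C)C(=O)C(OC(C)C)=C1CCCCCCCCCCCCCCC2=C(OC(C)C)C(=O)C2(O[Si](C)(C)C)C(OC)=CC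
F5 | step 5 | 3,3'-(tetradecane-1,14-diyl)bis{5-methoxy-6-methyl-2-(propan-2-yloxy)-4-[(trimethylsilyl)oxy]phenol} | C[Si](C)(C)Oc1c(OC)c(C)c(O)c(OC(C)C)c1CCCCCCCCCCCCCCc1c(OC(C)C)c(O)c(C)c(OC)c1O[Si](C)(C)C
F6 | step 4 | tributyl[(Z)-1-methoxyprop-1-en-2-yl]stannane | CCCC[Sn](CCCC)(CCCC)/C(C)=C\OC
F7 | step 7 | 3,3'-(tetradecane-1,14-diyl)bis[5-methoxy-6-methyl-2-(propan-2-yloxy)cyclohexa-2,5-diene-1,4-dione] | COC1=C(C)C(=O)C(OC(C)C)=C(CCCCCCCCCCCCCCC2=C(OC(C)C)C(=O)C(C)=C(OC)C2=O)C1=O
F8 | step 7 | 2-hydroxy-3-methyl-6-{14-[5-methoxy-4-methyl-3,6-dioxo-2-(propan-2-yloxy)cyclohexa-1,4-dien-1-yl]tetradecyl}-5-(propan-2-yloxy)cyclohexa-2,5-diene-1,4-dione | COC1=C(C)C(=O)C(OC(C)C)=C(CCCCCCCCCCCCCCC2=C(OC(C)C)C(=O)C(C)=C(O)C2=O)C1=O
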